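## Retrosynthetic overview
- Last step: remove three MOM ethers together. MOM tolerates organolithium reagents and comes off under acid mild enough for the ortho-prenyl phenols.
- Both prenyl C–C bonds are disconnected together to a 2',6'-dibromide (double Br/Li exchange, Cu, prenyl bromide). The prenyl groups go on last, so they never meet Pd or NBS.
- The biaryl bond C2–C1' comes from an iodide-selective Negishi coupling of 6-(MOMO)benzofuran-2-ylzinc chloride with a 2,4-dibromo-3-iodoresorcinol bis-MOM ether.
- The trihalide comes from 5-iodoresorcinol by MOM protection and double bromination, each Br entering para to one OMOM group.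
- Ring formation: none. The benzofuran (benzofuran-6-ol) and the resorcinol ring (5-iodoresorcinol) are both bought intact.

Assumption: the SMILES has no stereocentre and no E/Z alkene. It has no stereogenic axis either, because the 2' and 6' substituents are identical. The target is therefore achiral and no stereocontrol is needed. 5-Iodoresorcinol and benzofuran-6-ol are taken as catalogue chemicals.

## Route

**Step 1**
Reactants: 1, 5-iodoresorcinol (5-iodobenzene-1,3-diol); 2, chloromethyl methyl ether (MOMCl)
Product: 3, 1-iodo-3,5-bis(methoxymethoxy)benzene
Conditions: MOMCl (2.6 equiv), i-Pr2NEt (3.5 equiv), CH2Cl2, 0 °C → rt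
Reagents that add atoms: MOMCl, COCCl
Why: Williamson-type O-alkylation of both phenols gives base-stable, lithium-chelating acetal ethers, and the aryl iodide is inert.

**Step 2**
Reactants: 3; 4, N-bromosuccinimide
Product: 5, 2,4-dibromo-3-iodo-1,5-bis(methoxymethoxy)benzene
Conditions: NBS (2.05 equiv), MeCN, 0 °C → rt, dark
Reagents that add atoms: NBS, O=C1CCC(=O)N1Br
Why: In this electrophilic aromatic bromination each Br enters para to one OMOM and ortho to the other (the usual 4,6-dihalogenation of 5-substituted resorcinol ethers), while the site between the two OMOM groups reacts last, the C–I carbon is meta to both donors so ipso attack is disfavoured, and neutral NBS leaves MOM intact.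

**Step 3**
Reactants: 6, benzofuran-6-ol; 2, MOMCl
Product: 7, 6-(methoxymethoxy)-1-benzofuran
Conditions: MOMCl (1.3 equiv), i-Pr2NEt (2 equiv), CH2Cl2, 0 °C → rt
Reagents that add atoms: MOMCl, COCCl
Why: Williamson-type O-alkylation masks the acidic OH with the same group used on the other ring, so one final deprotection is enough.

**Step 4**
Reactants: 7 (1.1 equiv); 5 (1.0 equiv)
Product: 8, 2-[2,6-dibromo-3,5-bis(methoxymethoxy)phenyl]-6-(methoxymethoxy)-1-benzofuran
Conditions: 7, n-BuLi (1.0 equiv relative to 7), THF, −78 °C, 1 h; ZnCl2 (1.1 equiv), −78 °C → rt; then 5, Pd(PPh3)4 (5 mol %), THF, 50 °C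
Reagents that add atoms: none (both partners are listed as reactants; Li, Zn and Pd leave no atoms)
Why: Benzofuran is lithiated kinetically at C2 at −78 °C (OMOM-directed metalation needs higher temperature), and after zincation the Negishi cross-coupling occurs at C–I only, as for 1,3-dibromo-2-iodoarenes, because the electron-rich di-ortho-substituted C–Br bonds do not add to Pd(PPh3)4 at 50 °C with about one equivalent of zinc reagent.

**Step 5**
Reactants: 8; 9, prenyl bromide (1-bromo-3-methylbut-2-ene)
Product: 10, 2-[3,5-bis(methoxymethoxy)-2,6-bis(3-methylbut-2-en-1-yl)phenyl]-6-(methoxymethoxy)-1-benzofuran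
Conditions: t-BuLi (4.3 equiv), THF, −78 °C, 30 min; CuBr·SMe2 (2.2 equiv), −78 → −40 °C; prenyl bromide (3 equiv), −78 → 0 °C; aq NH4Cl/NH3 quench
Reagents that add atoms: prenyl bromide, CC(C)=CCBr
Why: Double bromine–lithium exchange is made irreversible by the second equivalent of t-BuLi per Br, each C–Li is chelated by its ortho OMOM with no ortho halide left to give an aryne, and after transmetalation the arylcopper displaces prenyl bromide at the primary carbon (SN2, α-attack) to give linear prenyl groups.

**Step 6**
Reactants: 10
Product: 11, Mulberrofuran V, 5-(6-hydroxy-1-benzofuran-2-yl)-4,6-bis(3-methylbut-2-en-1-yl)benzene-1,3-diol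
Conditions: 3 M aq HCl, MeOH, 45–50 °C, N2, stopped at full conversion (about 1–2 h)
Reagents that add atoms: none
Why: Acid-catalysed acetal methanolysis cleaves all three phenolic MOM ethers faster than the trisubstituted alkenes are protonated, so chroman formation is avoided, and no stereocentre is created or present.

## Compound list
1 | 5-iodoresorcinol | Oc1cc(O)cc(I)c1 | starting material
2 | chloromethyl methyl ether (MOMCl) | COCCl | starting material (reagent)
3 | 1-iodo-3,5-bis(methoxymethoxy)benzene | COCOc1cc(I)cc(OCOC)c1 | intermediate
4 | N-bromosuccinimide | O=C1CCC(=O)N1Br | starting material (reagent)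
5 | 2,4-dibromo-3-iodo-1,5-bis(methoxymethoxy)benzene | COCOc1cc(OCOC)c(Br)c(I)c1Br | intermediate
6 | benzofuran-6-ol | Oc1ccc2ccoc2c1 | starting material
7 | 6-(methoxymethoxy)-1-benzofuran | COCOc1ccc2ccoc2c1 | intermediate
8 | 2-[2,6-dibromo-3,5-bis(methoxymethoxy)phenyl]-6-(methoxymethoxy)-1-benzofuran | COCOc1ccc2cc(oc2c1)-c1c(Br)c(OCOC)cc(OCOC)c1Br | intermediate
9 | prenyl bromide | CC(C)=CCBr | starting material (reagent)
10 | tri-O-MOM mulberrofuran V | COCOc1ccc2cc(oc2c1)-c1c(CC=C(C)C)c(OCOC)cc(OCOC)c1CC=C(C)C | intermediate
11 | Mulberrofuran V (achiral) | CC(C)=CCc1c(O)cc(O)c(CC=C(C)C)c1-c1cc2ccc(O)cc2o1 | target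

## Step count
Total steps: 6
Longest linear sequence: 5 (1 → 3 → 5 → 8 → 10 → 11)

## Steps most likely to fail, with fallbacks
1. **Step 5.** The risks are an incomplete second Br/Li exchange, protonation giving the mono-prenyl product, or some γ-attack. Fallback: Pd-catalysed double allylation of 8 with allyl-Bpin or allyltributylstannane, which has no α/γ ambiguity. Follow it with double olefin cross-metathesis with 2-methyl-2-butene (Grubbs II) to turn allyl into prenyl (+1 step).
2. **Step 4.** The risks are a sluggish coupling at the di-ortho-bromo iodide or loss of I/Br selectivity. Fallback: build the furan ring instead of coupling onto it.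
   - Take 3,5-dihydroxybenzaldehyde through bis-MOM protection, NBS (2 equiv) and Ohira–Bestmann homologation to 2,6-dibromo-3,5-bis(MOMO)phenylacetylene.
   - Couple this by Sonogashira reaction with 2-iodo-5-(methoxymethoxy)phenol and close by 5-endo-dig cyclisation to the same compound 8.
3. **Step 6.** The risks are acid-induced cyclisation of an ortho-prenyl phenol to a 2,2-dimethylchroman, or MeOH addition to the alkene. Fallback: change the protecting-group plan to SEM ethers (SEMCl in steps 1 and 3). SEM is equally stable to BuLi and NBS and is not prone to retro-Brook migration. The final unmasking then uses fluoride (TBAF, THF/DMPU, heat) with no acid.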